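**Plan**

Retrosynthesis: cut the side-chain ester (C15–O–acyl), then the C14–O and C15–O bonds (allylic oxidations), then the lactone bonds C8–O and O–C12, then the C12 oxygens, and last the ring bond C6–C7 of the ten-membered carbocycle, which leads back to (2E,6E)-farnesyl diphosphate.
Forward: farnesol is diphosphorylated, a terpene synthase closes the carbocycle, C12 is oxidised to the acid, P450 hydroxylation of C8 closes the γ-lactone (second ring), then C15 is hydroxylated and acylated, C14 is oxidised, and the silyl group is removed.
Feature that allows the key step: C8 is an unactivated, non-allylic ring CH2 next to C7, whose arm C11(=C13)–C12O2H holds the carboxyl carbon γ to C8, so an α oxygen at C8 is trapped at once as the trans-fused five-membered lactone ring (C7, C8, O, C12, C11).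
Stereochemistry: C7 (R) comes from the synthase, C8 (S) from the face selectivity of the P450, C2' (S) from the Roche ester; C4=C5 keeps the E geometry of farnesol, and C1=C10 is turned ring-cis by the [2,3] shift of the SeO2 oxidation.

Key step: step 5

Remark: germacrane numbering is used (ring C1–C10, C14 on C10, C15 on C4, C11–C13 on C7, H-7 α); "ring-trans" and "ring-cis" say how the two ring bonds sit on an alkene, because the CIP E/Z label changes when a methyl becomes CH2O; the enzymatic steps are assumed to be run in vitro with recombinant enzymes, the C8 hydroxylase being a variant that delivers oxygen to the α face.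

**Route**

Step 1
Reactants: 1 (2E,6E)-farnesol
Product: 2 (2E,6E)-farnesyl chloride
Conditions: NCS, Me2S, CH2Cl2, −40 → 0 °C
Reagents that add atoms: N-chlorosuccinimide, O=C1CCC(=O)N1Cl
Why: Corey–Kim chlorination, in which chloride displaces the alkoxysulfonium ion of the primary allylic alcohol by SN2 at low temperature, so no allylic transposition occurs and the 2E and 6E alkenes are kept.

Step 2
Reactants: 2 (2E,6E)-farnesyl chloride
Product: 3 (2E,6E)-farnesyl diphosphate (triammonium salt)
Conditions: (n-Bu4N)3HP2O7, MeCN, rt; then Dowex 50W-X8 (NH4+ form), 25 mM NH4HCO3, 2% i-PrOH; cellulose chromatography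
Reagents that add atoms: tris(tetrabutylammonium) hydrogen diphosphate, CCCC[N+](CCCC)(CCCC)CCCC.CCCC[N+](CCCC)(CCCC)CCCC.CCCC[N+](CCCC)(CCCC)CCCC.OP(=O)([O-])OP(=O)([O-])[O-]; ammonium hydrogen carbonate (counter-ions), [NH4+].OC([O-])=O
Why: SN2 displacement of the primary allylic chloride by the hydrogen diphosphate anion in dry acetonitrile is the standard nucleophilic diphosphorylation of prenyl halides, and cation exchange then gives the water-soluble ammonium salt that terpene synthases accept.

Step 3
Reactants: 3 (2E,6E)-farnesyl diphosphate (triammonium salt)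
Product: 4 (+)-(7R)-germacrene A
Conditions: recombinant germacrene A synthase, MgCl2, HEPES-NaOH pH 7.5, DTT, glycerol, pentane overlay, 30 °C; cold neutral work-up
Reagents that add atoms: none
Why: Terpene synthase cation–olefin cyclisation, in which the enzyme ionises the allylic diphosphate with its magnesium ions, the distal alkene adds to the allyl cation to close the ten-membered ring through the C6–C7 bond, and loss of a methyl proton gives the isopropenyl group, the fold of the chain in the active site setting C7 as R while both E alkenes of farnesol pass into the ring unchanged.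

Step 4
Reactants: 4 (+)-(7R)-germacrene A
Product: 7 germacrene A acid [(7R)-germacra-1(10),4,11(13)-trien-12-oic acid], via 12-alcohol 5 (not isolated), via 12-aldehyde 6 (not isolated)
Conditions: germacrene A oxidase (CYP71AV-type P450) + cytochrome P450 reductase (yeast microsomes), NADP+ (cat.), D-glucose, glucose dehydrogenase, O2 (air), K2HPO4/KH2PO4 pH 7.5, 30 °C; extraction at pH 5.5, no heating
Reagents that add atoms: dioxygen, O=O
Why: Germacrene A oxidase is the native P450 for this hydrocarbon and oxidises the isopropenyl methyl three times in a row (allylic C–H hydroxylation, then alcohol to aldehyde and aldehyde to acid), all at a carbon remote from C7 and at neutral pH, where the acid-labile and heat-labile 1(10),4-diene survives.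

Step 5
Reactants: 7 germacrene A acid
Product: 9 (7R,8S)-germacra-1(10),4,11(13)-trien-12,8-olide (trans lactone; C8–O α), via 8α-hydroxy acid 8 (not isolated)
Conditions: germacrene A acid 8-hydroxylase (CYP71BL-type P450, α-face variant) + cytochrome P450 reductase (yeast microsomes), NADP+ (cat.), D-glucose, glucose dehydrogenase, O2 (air), thiol-free K2HPO4/KH2PO4 pH 7.5, dodecane overlay, 30 °C; then pH 6, EtOAc
Reagents that add atoms: dioxygen, O=O
Why: The oxoiron porphyrin radical cation of the haem abstracts the α hydrogen of C8 and returns hydroxyl to the same face before the radical can invert, the usual abstraction–rebound course of P450 C–H hydroxylation and the known 8-hydroxylation of germacrene A acid. The new hydroxyl of 8 lies γ to C12 and attacks the carboxyl carbon in a 5-exo-trig acyl substitution with loss of water, so the γ-lactone ring (C7, C8, O, C12, C11) closes without a reagent and both C8–O and O–C12 form in one operation. C8 (S, oxygen α) is the only new stereocentre and is fixed by the protein, which holds the substrate by its carboxylate and offers the haem one face of one methylene; C7 is not touched, so the ring fusion comes out trans. The step needs C8 to be chosen over six allylic CH2 or CH3 groups and three alkenes, and the α over the β hydrogen; no small oxidant would do this, and it rests on the binding pocket of a variant picked for α delivery. The ten-membered ring is flexible enough for the trans-disposed C7 arm and C8 oxygen to reach each other, and a thiol-free buffer with an organic overlay keeps the α-methylene lactone from conjugate addition.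

Step 6
Reactants: 9 (7R,8S)-germacra-1(10),4,11(13)-trien-12,8-olide
Product: 10 15-hydroxy lactone (C15 = CH2OH; C4=C5 still ring-trans)
Conditions: P450 BM3 (CYP102A1) variant selected for C15, NADP+ (cat.), D-glucose, glucose dehydrogenase, O2 (air), K2HPO4/KH2PO4 pH 8.0, 5% DMSO, 25 °C
Reagents that add atoms: dioxygen, O=O
Why: P450-catalysed allylic C–H hydroxylation of a germacranolide methyl group by engineered P450 BM3 variants is established, the allyl radical recombining with the iron-bound hydroxyl at the carbon it came from faster than it can rotate, so C4=C5 should stay ring-trans, and the variant is taken from a screen for C15 over C14, C9 and the alkenes.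

Step 7
Reactants: 11 methyl (S)-3-hydroxy-2-methylpropanoate
Product: 12 methyl (S)-3-(tert-butyldimethylsilyloxy)-2-methylpropanoate
Conditions: TBSCl, imidazole, CH2Cl2, 0 °C → rt
Reagents that add atoms: tert-butyldimethylsilyl chloride, CC(C)(C)[Si](C)(C)Cl
Why: Silyl ether formation on the primary alcohol through the N-silylimidazolium ion, with no bond to the stereocentre broken.

Step 8
Reactants: 12 methyl (S)-3-(tert-butyldimethylsilyloxy)-2-methylpropanoate
Product: 13 (S)-3-(tert-butyldimethylsilyloxy)-2-methylpropanoic acid
Conditions: LiOH, THF/MeOH/H2O, 0 °C → rt; then cold 1 M HCl to pH 4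
Reagents that add atoms: lithium hydroxide, [Li+].[OH-]
Why: Ester saponification by acyl–oxygen cleavage with LiOH at 0 °C, conditions under which α-epimerisation and β-elimination of the silyloxy group are slow, followed by brief mild acidification that the primary TBS ether tolerates.

Step 9
Reactants: 10 15-hydroxy lactone; 13 (S)-3-(tert-butyldimethylsilyloxy)-2-methylpropanoic acid
Product: 14 C15 ester of 10 with acid 13
Conditions: DCC, DMAP (0.1 equiv), CH2Cl2, 0 °C → rt
Reagents that add atoms: none
Why: Steglich esterification, in which the DCC-activated acid is passed on by DMAP to the unhindered primary allylic alcohol, a method in regular use for allylic alcohols of α-methylene lactone germacranolides, and low temperature with little DMAP guards the α-stereocentre of the acid.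

Step 10
Reactants: 14 C15 ester of 10 with acid 13
Product: 17 14-hydroxy ester (C14 = CH2OH; C1=C10 ring-cis), via allylseleninic acid 15 (not isolated), via selenium ester 16 (not isolated)
Conditions: SeO2 (0.5 equiv), t-BuOOH (5.5 M in decane), CH2Cl2, 0 °C → rt
Reagents that add atoms: selenium dioxide (delivers the C14 oxygen), O=[Se]=O; tert-butyl hydroperoxide (terminal oxidant that restores it), CC(C)(C)OO
Why: Riley oxidation, in which SeO2 adds to C1 in an ene reaction that takes a hydrogen from C14 and the [2,3]-sigmatropic shift of the allylseleninic acid then carries oxygen to C14 and re-forms C1=C10 with the CH2O group trans to C2, which is the ring-cis geometry (the known outcome for germacranolide 1(10)-alkenes), while C4=C5 is deactivated by its allylic acyloxy group and the methylene lactone is too electron-poor to react.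

Step 11
Reactants: 17 14-hydroxy ester
Product: 18 CNP0241696.1 (target)
Conditions: HF·pyridine, pyridine, THF, 0 °C → rt
Reagents that add atoms: none
Why: Fluoride cleavage of the primary silyl ether with buffered HF·pyridine, mildly acidic conditions that leave both esters, the allylic alcohol, the alkene geometries and the Michael acceptor alone and avoid the β-elimination that basic fluoride could cause in the β-hydroxy ester.

**Compound list**

1 | (2E,6E)-farnesol | CC(C)=CCC/C(C)=C/CC/C(C)=C/CO | starting material
2 | (2E,6E)-farnesyl chloride | CC(C)=CCC/C(C)=C/CC/C(C)=C/CCl | intermediate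
3 | (2E,6E)-farnesyl diphosphate, triammonium salt | CC(C)=CCC/C(C)=C/CC/C(C)=C/COP(=O)([O-])OP(=O)([O-])[O-].[NH4+].[NH4+].[NH4+] | intermediate
4 | (+)-(7R)-germacrene A, (1(10)E,4E)-germacra-1(10),4,11-triene | C1C/C(C)=C/CC/C(C)=C/C[C@@H]1C(C)=C | intermediate
5 | (7R)-germacra-1(10),4,11(13)-trien-12-ol | C1C/C(C)=C/CC/C(C)=C/C[C@@H]1C(=C)CO | intermediate (not isolated)
6 | (7R)-germacra-1(10),4,11(13)-trien-12-al | C1C/C(C)=C/CC/C(C)=C/C[C@@H]1C(=C)C=O | intermediate (not isolated)
7 | germacrene A acid, (1(10)E,4E,7R)-germacra-1(10),4,11(13)-trien-12-oic acid | C1C/C(C)=C/CC/C(C)=C/C[C@@H]1C(=C)C(=O)O | intermediate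
8 | (7R,8S)-8α-hydroxygermacrene A acid | O[C@H]1C/C(C)=C/CC/C(C)=C/C[C@@H]1C(=C)C(=O)O | intermediate (not isolated)
9 | (7R,8S)-germacra-1(10),4,11(13)-trien-12,8-olide; trans-fused α-methylene-γ-lactone on the (1(10)E,4E) ring, C8–O α | C=C1C(=O)O[C@H]2C/C(C)=C/CC/C(C)=C/C[C@H]12 | intermediate
10 | 15-hydroxy lactone; as 9 with C15 = CH2OH, C4=C5 ring-trans (CIP 4Z) | C=C1C(=O)O[C@H]2C/C(C)=C/CC/C(CO)=C/C[C@H]12 | intermediate
11 | methyl (S)-3-hydroxy-2-methylpropanoate | COC(=O)[C@@H](C)CO | starting material
12 | methyl (S)-3-(tert-butyldimethylsilyloxy)-2-methylpropanoate | COC(=O)[C@@H](C)CO[Si](C)(C)C(C)(C)C | intermediate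
13 | (S)-3-(tert-butyldimethylsilyloxy)-2-methylpropanoic acid | OC(=O)[C@@H](C)CO[Si](C)(C)C(C)(C)C | intermediate
14 | C15 (S)-3-(tert-butyldimethylsilyloxy)-2-methylpropanoate of 10 | C=C1C(=O)O[C@H]2C/C(C)=C/CC/C(COC(=O)[C@@H](C)CO[Si](C)(C)C(C)(C)C)=C/C[C@H]12 | intermediate
15 | allylseleninic acid; Se on C1 (outer, β face expected), C10=C14 exocyclic | C=C1C(=O)O[C@H]2CC(=C)[C@H]([Se](=O)O)CC/C(COC(=O)[C@@H](C)CO[Si](C)(C)C(C)(C)C)=C/C[C@H]12 | intermediate (not isolated)
16 | C14–O–Se–OH ester of divalent selenium; C1=C10 ring-cis | C=C1C(=O)O[C@H]2C/C(CO[Se]O)=C\CC/C(COC(=O)[C@@H](C)CO[Si](C)(C)C(C)(C)C)=C/C[C@H]12 | intermediate (not isolated)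
17 | 14-hydroxy ester; as 14 with C14 = CH2OH and C1=C10 ring-cis | C=C1C(=O)O[C@H]2C/C(CO)=C\CC/C(COC(=O)[C@@H](C)CO[Si](C)(C)C(C)(C)C)=C/C[C@H]12 | intermediate
18 | CNP0241696.1; (7R,8S)-14-hydroxy-15-[(S)-3-hydroxy-2-methylpropanoyloxy]germacra-1(10),4,11(13)-trien-12,8-olide, C1=C10 ring-cis, C4=C5 ring-trans | C=C1C(=O)O[C@H]2C/C(CO)=C\CC/C(COC(=O)[C@@H](C)CO)=C/C[C@H]12 | target

**Totals and risks**

Total step count: 11. Longest linear sequence: 9 steps (steps 1–6, 9, 10, 11); the side chain takes 2 steps (7, 8) and joins at step 9.

Steps most likely to fail: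

Step 6. The hydroxylase may not tell C15 from C14, or may epoxidise a ring alkene, because the lactone offers the protein no polar handle. In that case the oxidation is moved in front of the lactonisation, where the free carboxylate can serve as the recognition element that P450 BM3 uses for its native fatty acid substrates. Setting out from 7, a BM3 variant screened on the acid (same cofactor system) would give 15-hydroxygermacrene A acid F1. The 8-hydroxylase of step 5 would then take F1 to 8α,15-dihydroxygermacrene A acid F2, which lactonises as 8 does and rejoins the route at 10.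

Step 5. Oxygen may be delivered to the β face of C8, which gives a hydroxy acid that does not close to the trans lactone. A β-selective hydroxylase of the same family is then used on purpose: from 7 it would give 8β-hydroxygermacrene A acid F3, a stable hydroxy acid. A Mitsunobu lactonisation (PPh3, DIAD, THF, 0 °C) would let the carboxylate displace the activated C8 oxygen with inversion, which makes the α C8–O bond and returns to 9.

Step 10. The new allylic alcohol may be over-oxidised to the enal, the ene reaction may compete at other allylic CH2 groups, or the acidic selenium species may trigger transannular cyclisation of the 1(10),4-diene. A selenium-free detour sets out from 14. A Schenck ene reaction (O2, hν, tetraphenylporphyrin, CH2Cl2, 0 °C), which on germacranolide 1(10)-alkenes takes a hydrogen from C14, would give the 1-hydroperoxide with exocyclic C10=C14 F4. PPh3 reduces it to the 1-hydroxy-10(14)-ene F5. Ph3SiOReO3 (cat.) in Et2O at −50 → 0 °C then shifts the hydroxyl to C14 through a chair-like [3,3] transposition of the perrhenate ester, which places C2 equatorial and so re-forms C1=C10 ring-cis, arriving at 17.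

**Further compounds**

F1 | step 6 | 15-hydroxygermacrene A acid | C1C/C(C)=C/CC/C(CO)=C/C[C@@H]1C(=C)C(=O)O
F2 | step 6 | 8α,15-dihydroxygermacrene A acid | O[C@H]1C/C(C)=C/CC/C(CO)=C/C[C@@H]1C(=C)C(=O)O
F3 | step 5 | 8β-hydroxygermacrene A acid | O[C@@H]1C/C(C)=C/CC/C(C)=C/C[C@@H]1C(=C)C(=O)O
F4 | step 10 | 1β-hydroperoxy-10(14)-ene derived from 14 | C=C1C(=O)O[C@H]2CC(=C)[C@H](OO)CC/C(COC(=O)[C@@H](C)CO[Si](C)(C)C(C)(C)C)=C/C[C@H]12
F5 | step 10 | 1β-hydroxy-10(14)-ene derived from 14 | C=C1C(=O)O[C@H]2CC(=C)[C@H](O)CC/C(COC(=O)[C@@H](C)CO[Si](C)(C)C(C)(C)C)=C/C[C@H]12
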